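**Retrosynthetic overview**
- The pyran ring is closed last, by 6-endo-dig hydroalkoxylation (O2–C3) of an ynenone that carries the C8a–CH2OH group.
- The ynenone comes from a saturated 5-alkynyl ketone by Saegusa–Ito dehydrogenation; the C8 orsellinate and the C7–OH come from opening a 7,8-epoxy ketone with orsellinic acid (inversion at C8).
- The epoxy ketone comes from nucleophilic epoxidation of a 2-methylcyclohex-2-enone anti to the C8a substituent; the propenyl group is added by Sonogashira coupling.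
- The carbocycle is formed first, by an enantioselective enamine Michael addition of 3-silyloxypropanal to an enynone (sets C8a, forms C8a–C4a) followed by aldol condensation; the enynone comes from a Horner–Wadsworth–Emmons reaction.

Assumption: compounds 1, 2, 4, 10 and 12 are taken as catalogue items; atom labels C1–C8a below are the isochromene positions of the target.

**Step 1**
Reactants: 1 diethyl (2-oxobutyl)phosphonate; 2 3-(trimethylsilyl)prop-2-ynal
Product: 3 (4E)-7-(trimethylsilyl)hept-4-en-6-yn-3-one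
Conditions: LiCl, i-Pr2NEt, MeCN, 0 °C to rt
Reagents that add atoms: none
Why: Horner–Wadsworth–Emmons olefination under Masamune–Roush conditions, in which the stabilised β-keto phosphonate anion gives the E-enone and the non-nucleophilic base spares the ynal and the silyl alkyne.

**Step 2**
Reactants: 3 (4E)-7-(trimethylsilyl)hept-4-en-6-yn-3-one; 4 3-{[tert-butyl(dimethyl)silyl]oxy}propanal
Product: 7 (4S,5S)-4-({[tert-butyl(dimethyl)silyl]oxy}methyl)-2-methyl-5-[(trimethylsilyl)ethynyl]cyclohex-2-en-1-one, via Michael keto-aldehyde 5 (not isolated), via ketol 6 (not isolated)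
Conditions: (S)-2-[methoxy(diphenyl)methyl]pyrrolidine (20 mol%), ethyl 3,4-dihydroxybenzoate (40 mol%), neat, 4 °C to rt; then TsOH·H2O (20 mol%), toluene, 40 °C
Reagents that add atoms: none
Why: Proposed new method: enamine Michael addition of an aldehyde to a β-alkynyl (2-en-4-ynyl) ketone, in which the E-enamine of 4 attacks the β-carbon of 3 (carbonyl hydrogen-bonded to the catechol co-catalyst) from the face remote from the CPh2OMe group and so sets C8a as S and forms the C8a–C4a bond; the linear, electron-withdrawing alkynyl group should keep the β-carbon accessible and the Me3Si cap should block 1,6-attack; the closest known reactions are the diarylprolinol-ether Michael additions of aldehydes to vinyl ketones and to nitroenynes, and the ring is then closed by a standard acid-mediated intramolecular aldol condensation (C7 onto C8).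

**Step 3**
Reactants: 7 (4S,5S)-4-({[tert-butyl(dimethyl)silyl]oxy}methyl)-2-methyl-5-[(trimethylsilyl)ethynyl]cyclohex-2-en-1-one
Product: 9 (1S,4S,5S,6S)-5-({[tert-butyl(dimethyl)silyl]oxy}methyl)-4-ethynyl-1-methyl-7-oxabicyclo[4.1.0]heptan-2-one, via ethynyl enone 8 (not isolated)
Conditions: 30% H2O2 (3 equiv), NaOH (0.5 equiv), MeOH, 0 °C
Reagents that add atoms: hydrogen peroxide, OO
Why: Weitz–Scheffer nucleophilic epoxidation after methanolic hydroxide strips the alkynyl Me3Si group; hydroperoxide adds axially to C8 anti to the adjacent CH2OTBS group (the slim ethynyl group tolerates the axial position), so the 7,8-epoxide lies on the face opposite C1 and fixes C7 as S.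

**Step 4**
Reactants: 9 (1S,4S,5S,6S)-5-({[tert-butyl(dimethyl)silyl]oxy}methyl)-4-ethynyl-1-methyl-7-oxabicyclo[4.1.0]heptan-2-one; 10 (1E)-1-bromoprop-1-ene
Product: 11 (1S,4S,5S,6S)-5-({[tert-butyl(dimethyl)silyl]oxy}methyl)-1-methyl-4-[(3E)-pent-3-en-1-yn-1-yl]-7-oxabicyclo[4.1.0]heptan-2-one
Conditions: PdCl2(PPh3)2 (3 mol%), CuI (6 mol%), Et3N, THF, rt
Reagents that add atoms: none
Why: Sonogashira coupling of the terminal alkyne with the vinyl bromide keeps the E geometry, and the epoxy ketone is inert to triethylamine at room temperature.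

**Step 5**
Reactants: 11 (1S,4S,5S,6S)-5-({[tert-butyl(dimethyl)silyl]oxy}methyl)-1-methyl-4-[(3E)-pent-3-en-1-yn-1-yl]-7-oxabicyclo[4.1.0]heptan-2-one; 12 orsellinic acid (2,4-dihydroxy-6-methylbenzoic acid)
Product: 13 (1R,2S,5S,6S)-6-({[tert-butyl(dimethyl)silyl]oxy}methyl)-2-hydroxy-2-methyl-3-oxo-5-[(3E)-pent-3-en-1-yn-1-yl]cyclohexyl 2,4-dihydroxy-6-methylbenzoate
Conditions: 12 (2 equiv), Cs2CO3 (0.25 equiv), DMF, 60 °C
Reagents that add atoms: none
Why: SN2 opening of the α-methyl-α,β-epoxy ketone by the carboxylate at the secondary β-carbon C8 (the tertiary α-keto carbon C7 is blocked), trans-diaxial with inversion, which sets C8 as R, builds the hindered aryl ester through its oxygen and leaves the C7 oxygen as the tertiary alcohol trans to the ester.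

**Step 6**
Reactants: 13 (1R,2S,5S,6S)-6-({[tert-butyl(dimethyl)silyl]oxy}methyl)-2-hydroxy-2-methyl-3-oxo-5-[(3E)-pent-3-en-1-yn-1-yl]cyclohexyl 2,4-dihydroxy-6-methylbenzoate
Product: 16 (1R,2S,6S)-2-({[tert-butyl(dimethyl)silyl]oxy}methyl)-6-hydroxy-6-methyl-5-oxo-3-[(3E)-pent-3-en-1-yn-1-yl]cyclohex-3-en-1-yl 2,4-dihydroxy-6-methylbenzoate, via tetrakis-silyl enol ether 14 (not isolated), via tris-silyl enone 15 (not isolated)
Conditions: Me3SiOTf (6 equiv), Et3N, CH2Cl2, 0 °C; Pd(OAc)2 (1.2 equiv), MeCN, rt; citric acid, MeOH, rt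
Reagents that add atoms: none
Why: Saegusa–Ito oxidation, in which enolisation can only go toward C5 (C7 is quaternary) and β-hydride elimination removes the C4a hydrogen to give the conjugated ynenone, erasing the C4a centre, while the transiently silylated hydroxyls are freed on methanolic work-up.

**Step 7**
Reactants: 16 (1R,2S,6S)-2-({[tert-butyl(dimethyl)silyl]oxy}methyl)-6-hydroxy-6-methyl-5-oxo-3-[(3E)-pent-3-en-1-yn-1-yl]cyclohex-3-en-1-yl 2,4-dihydroxy-6-methylbenzoate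
Product: 18 (7S,8R,8aS)-7-hydroxy-7-methyl-6-oxo-3-[(1E)-prop-1-en-1-yl]-6,7,8,8a-tetrahydro-1H-isochromen-8-yl 2,4-dihydroxy-6-methylbenzoate (target), via primary alcohol 17 (not isolated)
Conditions: HF·pyridine, THF, 0 °C; then Ph3PAuNTf2 (2 mol%), CH2Cl2, rt
Reagents that add atoms: none
Why: Fluoride removes the primary silyl ether and cationic monovalent gold activates the alkyne for 6-endo-dig hydroalkoxylation at C3 (the Michael terminus of the ynenone, also stabilised by the propenyl group), so the pyran ring closes under non-basic conditions that leave C7, C8 and C8a untouched.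

**Compound list**
1 | diethyl (2-oxobutyl)phosphonate | CCC(=O)CP(=O)(OCC)OCC | starting material
2 | 3-(trimethylsilyl)prop-2-ynal | C[Si](C)(C)C#CC=O | starting material
3 | (4E)-7-(trimethylsilyl)hept-4-en-6-yn-3-one | CCC(=O)/C=C/C#C[Si](C)(C)C | intermediate
4 | 3-{[tert-butyl(dimethyl)silyl]oxy}propanal | O=CCCO[Si](C)(C)C(C)(C)C | starting material
5 | (2S,3S)-2-({[tert-butyl(dimethyl)silyl]oxy}methyl)-5-oxo-3-[(trimethylsilyl)ethynyl]heptanal (expected major C3 epimer; this centre is removed in step 6) | O=C[C@@H]([C@@H](C#C[Si](C)(C)C)CC(=O)CC)CO[Si](C)(C)C(C)(C)C | intermediate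
6 | (4S,5S)-4-({[tert-butyl(dimethyl)silyl]oxy}methyl)-3-hydroxy-2-methyl-5-[(trimethylsilyl)ethynyl]cyclohexan-1-one (epimers at C2 and C3) | O=C1C[C@H](C#C[Si](C)(C)C)[C@@H](CO[Si](C)(C)C(C)(C)C)C(O)C1C | intermediate
7 | (4S,5S)-4-({[tert-butyl(dimethyl)silyl]oxy}methyl)-2-methyl-5-[(trimethylsilyl)ethynyl]cyclohex-2-en-1-one | CC1=C[C@H](CO[Si](C)(C)C(C)(C)C)[C@@H](C#C[Si](C)(C)C)CC1=O | intermediate
8 | (4S,5S)-4-({[tert-butyl(dimethyl)silyl]oxy}methyl)-5-ethynyl-2-methylcyclohex-2-en-1-one | CC1=C[C@H](CO[Si](C)(C)C(C)(C)C)[C@@H](C#C)CC1=O | intermediate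
9 | (1S,4S,5S,6S)-5-({[tert-butyl(dimethyl)silyl]oxy}methyl)-4-ethynyl-1-methyl-7-oxabicyclo[4.1.0]heptan-2-one | C[C@]12O[C@H]1[C@H](CO[Si](C)(C)C(C)(C)C)[C@@H](C#C)CC2=O | intermediate
10 | (1E)-1-bromoprop-1-ene | C/C=C/Br | starting material
11 | (1S,4S,5S,6S)-5-({[tert-butyl(dimethyl)silyl]oxy}methyl)-1-methyl-4-[(3E)-pent-3-en-1-yn-1-yl]-7-oxabicyclo[4.1.0]heptan-2-one | C[C@]12O[C@H]1[C@H](CO[Si](C)(C)C(C)(C)C)[C@@H](C#C/C=C/C)CC2=O | intermediate
12 | orsellinic acid (2,4-dihydroxy-6-methylbenzoic acid) | Cc1cc(O)cc(O)c1C(=O)O | starting material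
13 | (1R,2S,5S,6S)-6-({[tert-butyl(dimethyl)silyl]oxy}methyl)-2-hydroxy-2-methyl-3-oxo-5-[(3E)-pent-3-en-1-yn-1-yl]cyclohexyl 2,4-dihydroxy-6-methylbenzoate | C/C=C/C#C[C@H]1CC(=O)[C@@](C)(O)[C@H](OC(=O)c2c(C)cc(O)cc2O)[C@@H]1CO[Si](C)(C)C(C)(C)C | intermediate
14 | tetrakis(trimethylsilyl) derivative of 13: C6 trimethylsilyl enol ether (C5=C6), C7–OSiMe3 and both phenolic OSiMe3 | C/C=C/C#C[C@H]1C=C(O[Si](C)(C)C)[C@@](C)(O[Si](C)(C)C)[C@H](OC(=O)c2c(C)cc(O[Si](C)(C)C)cc2O[Si](C)(C)C)[C@@H]1CO[Si](C)(C)C(C)(C)C | intermediate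
15 | tris(trimethylsilyl) ether of 16: C7–OSiMe3 and both phenolic OSiMe3 | C/C=C/C#CC1=CC(=O)[C@@](C)(O[Si](C)(C)C)[C@H](OC(=O)c2c(C)cc(O[Si](C)(C)C)cc2O[Si](C)(C)C)[C@@H]1CO[Si](C)(C)C(C)(C)C | intermediate
16 | (1R,2S,6S)-2-({[tert-butyl(dimethyl)silyl]oxy}methyl)-6-hydroxy-6-methyl-5-oxo-3-[(3E)-pent-3-en-1-yn-1-yl]cyclohex-3-en-1-yl 2,4-dihydroxy-6-methylbenzoate | C/C=C/C#CC1=CC(=O)[C@@](C)(O)[C@H](OC(=O)c2c(C)cc(O)cc2O)[C@@H]1CO[Si](C)(C)C(C)(C)C | intermediate
17 | (1R,2S,6S)-6-hydroxy-2-(hydroxymethyl)-6-methyl-5-oxo-3-[(3E)-pent-3-en-1-yn-1-yl]cyclohex-3-en-1-yl 2,4-dihydroxy-6-methylbenzoate | C/C=C/C#CC1=CC(=O)[C@@](C)(O)[C@H](OC(=O)c2c(C)cc(O)cc2O)[C@@H]1CO | intermediate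
18 | (7S,8R,8aS)-7-hydroxy-7-methyl-6-oxo-3-[(1E)-prop-1-en-1-yl]-6,7,8,8a-tetrahydro-1H-isochromen-8-yl 2,4-dihydroxy-6-methylbenzoate | C/C=C/C1=CC2=CC(=O)[C@@](C)(O)[C@H](OC(=O)c3c(C)cc(O)cc3O)[C@@H]2CO1 | target

**Step count**
Total steps: 7. Longest linear sequence: 7.

**Three steps most likely to fail**

1. Step 2, the new Michael addition. The β-alkynyl enone may not turn over under enamine catalysis, or may take the aldehyde at the alkyne terminus (1,6). The fallback sets out from 4 and comes back at 13, using the established vinyl-ketone version and bringing in the alkyne later. Compound 4 and pent-1-en-3-one under the same amine/catechol pair, then TsOH, give (4R)-4-({[tert-butyl(dimethyl)silyl]oxy}methyl)-2-methylcyclohex-2-en-1-one F1. H2O2/NaOH gives the trans epoxy ketone (1S,5S,6S)-5-({[tert-butyl(dimethyl)silyl]oxy}methyl)-1-methyl-7-oxabicyclo[4.1.0]heptan-2-one F2. Orsellinic acid 12 with Cs2CO3 opens it to (1R,2S,6S)-6-({[tert-butyl(dimethyl)silyl]oxy}methyl)-2-hydroxy-2-methyl-3-oxocyclohexyl 2,4-dihydroxy-6-methylbenzoate F3. Saegusa–Ito oxidation gives (1R,2S,6S)-2-({[tert-butyl(dimethyl)silyl]oxy}methyl)-6-hydroxy-6-methyl-5-oxocyclohex-3-en-1-yl 2,4-dihydroxy-6-methylbenzoate F4. Conjugate addition of Me2AlC≡CSiMe3 (Ni(acac)2, i-Bu2AlH catalyst, excess alane for the free hydroxyls) anti to the CH2OTBS group gives (1R,2S,5S,6S)-6-({[tert-butyl(dimethyl)silyl]oxy}methyl)-2-hydroxy-2-methyl-3-oxo-5-[(trimethylsilyl)ethynyl]cyclohexyl 2,4-dihydroxy-6-methylbenzoate F5. A fluoride-triggered Sonogashira coupling of F5 with 10 (CsF, PdCl2(PPh3)2, CuI, Et3N, DMF) gives 13, where the route resumes.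

2. Step 3, the face of epoxidation. The Michael step is expected to place the alkynyl group trans to the CH2OTBS group, so the two substituents direct the peroxide to opposite faces, and attack syn to CH2OTBS would give the wrong C7/C8 configuration. The fallback sets out from 7 and comes back at 9, delivering the epoxide from a hydroxyl instead. Luche reduction (NaBH4, CeCl3·7H2O, MeOH, −78 °C; axial hydride attack) gives the allylic alcohol (1R,4S,5S)-4-({[tert-butyl(dimethyl)silyl]oxy}methyl)-2-methyl-5-[(trimethylsilyl)ethynyl]cyclohex-2-en-1-ol F6, whose hydroxyl lies on the face opposite the CH2OTBS group. VO(acac)2/t-BuOOH epoxidises syn to that hydroxyl to give (1R,2R,4S,5S,6S)-5-({[tert-butyl(dimethyl)silyl]oxy}methyl)-1-methyl-4-[(trimethylsilyl)ethynyl]-7-oxabicyclo[4.1.0]heptan-2-ol F7. Dess–Martin periodinane returns the ketone (1S,4S,5S,6S)-5-({[tert-butyl(dimethyl)silyl]oxy}methyl)-1-methyl-4-[(trimethylsilyl)ethynyl]-7-oxabicyclo[4.1.0]heptan-2-one F8, and K2CO3/MeOH removes the alkynyl silyl group to give 9.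

3. Step 5, the epoxide opening. The salicylate-type carboxylate is a weak nucleophile and C8 is flanked by a quaternary and a tertiary carbon. The fallback sets out from 11 and comes back at 13, making the C8–O bond with water and the ester afterwards. Dilute HClO4 in THF/H2O at 0 °C opens the epoxide at C8 with inversion to the trans-diol (2S,3R,4S,5S)-4-({[tert-butyl(dimethyl)silyl]oxy}methyl)-2,3-dihydroxy-2-methyl-5-[(3E)-pent-3-en-1-yn-1-yl]cyclohexan-1-one F9. Orsellinic acid 12 is converted (acetone, trifluoroacetic anhydride, trifluoroacetic acid) into 7-hydroxy-2,2,5-trimethyl-4H-1,3-benzodioxin-4-one F10. Irradiation of F10 (300 nm, CH2Cl2) generates the quinoketene, which acylates the less hindered secondary hydroxyl of F9 under neutral conditions to give 13.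

**Further compounds**
F1 | step 2 | (4R)-4-({[tert-butyl(dimethyl)silyl]oxy}methyl)-2-methylcyclohex-2-en-1-one | CC1=C[C@H](CO[Si](C)(C)C(C)(C)C)CCC1=O
F2 | step 2 | (1S,5S,6S)-5-({[tert-butyl(dimethyl)silyl]oxy}methyl)-1-methyl-7-oxabicyclo[4.1.0]heptan-2-one | C[C@]12O[C@H]1[C@H](CO[Si](C)(C)C(C)(C)C)CCC2=O
F3 | step 2 | (1R,2S,6S)-6-({[tert-butyl(dimethyl)silyl]oxy}methyl)-2-hydroxy-2-methyl-3-oxocyclohexyl 2,4-dihydroxy-6-methylbenzoate | C1CC(=O)[C@@](C)(O)[C@H](OC(=O)c2c(C)cc(O)cc2O)[C@@H]1CO[Si](C)(C)C(C)(C)C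
F4 | step 2 | (1R,2S,6S)-2-({[tert-butyl(dimethyl)silyl]oxy}methyl)-6-hydroxy-6-methyl-5-oxocyclohex-3-en-1-yl 2,4-dihydroxy-6-methylbenzoate | C1=CC(=O)[C@@](C)(O)[C@H](OC(=O)c2c(C)cc(O)cc2O)[C@@H]1CO[Si](C)(C)C(C)(C)C
F5 | step 2 | (1R,2S,5S,6S)-6-({[tert-butyl(dimethyl)silyl]oxy}methyl)-2-hydroxy-2-methyl-3-oxo-5-[(trimethylsilyl)ethynyl]cyclohexyl 2,4-dihydroxy-6-methylbenzoate | C[Si](C)(C)C#C[C@H]1CC(=O)[C@@](C)(O)[C@H](OC(=O)c2c(C)cc(O)cc2O)[C@@H]1CO[Si](C)(C)C(C)(C)C
F6 | step 3 | (1R,4S,5S)-4-({[tert-butyl(dimethyl)silyl]oxy}methyl)-2-methyl-5-[(trimethylsilyl)ethynyl]cyclohex-2-en-1-ol | CC1=C[C@H](CO[Si](C)(C)C(C)(C)C)[C@@H](C#C[Si](C)(C)C)C[C@H]1O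
F7 | step 3 | (1R,2R,4S,5S,6S)-5-({[tert-butyl(dimethyl)silyl]oxy}methyl)-1-methyl-4-[(trimethylsilyl)ethynyl]-7-oxabicyclo[4.1.0]heptan-2-ol | C[C@]12O[C@H]1[C@H](CO[Si](C)(C)C(C)(C)C)[C@@H](C#C[Si](C)(C)C)C[C@H]2O
F8 | step 3 | (1S,4S,5S,6S)-5-({[tert-butyl(dimethyl)silyl]oxy}methyl)-1-methyl-4-[(trimethylsilyl)ethynyl]-7-oxabicyclo[4.1.0]heptan-2-one | C[C@]12O[C@H]1[C@H](CO[Si](C)(C)C(C)(C)C)[C@@H](C#C[Si](C)(C)C)CC2=O
F9 | step 5 | (2S,3R,4S,5S)-4-({[tert-butyl(dimethyl)silyl]oxy}methyl)-2,3-dihydroxy-2-methyl-5-[(3E)-pent-3-en-1-yn-1-yl]cyclohexan-1-one | C/C=C/C#C[C@H]1CC(=O)[C@@](C)(O)[C@H](O)[C@@H]1CO[Si](C)(C)C(C)(C)C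
F10 | step 5 | 7-hydroxy-2,2,5-trimethyl-4H-1,3-benzodioxin-4-one | Cc1cc(O)cc2OC(C)(C)OC(=O)c12
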